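**Retrosynthetic overview** (carbocycle atoms: C1 = CH bearing the pentenyl group, C2 = C(CH3)(O), C3 = CH(O), C4 = C(CH3)=, C5 = CH=, C6 = C(CH3)(pyranonyl))
1. The C2–C3 oxirane and the C4=C5 alkene are made last from the ring diene C2=C3–C4=C5 of 22, by singlet-oxygen [4+2] addition and phosphine deoxygenation of the endoperoxide 23.
2. Diene 22 comes from dienone 17: C1–H is set from C6 by 1,2-reduction at C5 and a suprafacial [1,5]-hydrogen shift C5→C1, and the C5 oxygen then leaves as triflate.
3. Dienone 17 comes from cyclohex-3-enone 13 by asymmetric phase-transfer methylation at C6 (the only external source of chirality), C4 methylation and dehydrogenation.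
4. Ketone 13 comes from cyclopentenone 11 and pyranonyldiazomethane 7: diazo-aldol union, then a Rh-carbenoid 1,2-alkenyl shift that inserts C6 between C5 and C1 and enlarges the five-membered ring to the carbocycle. Ring order: pyranone (step 2), cyclopentenone (bought), six-membered carbocycle (step 7), peroxide bridge (step 14), oxirane (step 15).
5. Enabling feature: C6 is bonded to C-2 of the electron-poor 4-pyranone, so it can enter as a pyranone-stabilised diazo carbon, and its ring neighbours C5 and C1 are the carbonyl carbon and the sp2 α-carbon of a 2-alkenylcyclopent-2-enone.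

Key step: step 7

Remark: compounds 1, 2, 8 and 9 and all reagents are taken as purchasable, and the antipode of the chiral phase-transfer catalyst in step 8 is the one that gives the (R)-configured quaternary carbon (to be fixed by a short screen).

Step 1
Reactants: 1 methyl 2-methyl-3-oxopentanoate; 2 N-methoxy-N-methylacetamide
Product: 3 methyl 2,4-dimethyl-3,5-dioxohexanoate
Conditions: NaH, THF, 0 °C; n-BuLi, −10 °C; then 2, −10 °C → rt; aq. HCl
Reagents that add atoms: none
Why: γ-Acylation of the β-keto ester dianion (Weiler dianion) by the Weinreb amide, whose chelated adduct stops at the ketone stage, gives the triketide, in which all stereocentres are enolisable and irrelevant.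

Step 2
Reactants: 3 methyl 2,4-dimethyl-3,5-dioxohexanoate
Product: 4 4-hydroxy-3,5,6-trimethyl-2H-pyran-2-one
Conditions: DBU, toluene, 80 °C; aq. HCl
Reagents that add atoms: none
Why: Base-mediated lactonisation of the C5 enol oxygen onto the methyl ester (6-exo-trig cyclocondensation of a 3,5-diketo ester) is the standard entry to 4-hydroxy-2-pyranones.

Step 3
Reactants: 4 4-hydroxy-3,5,6-trimethyl-2H-pyran-2-one
Product: 5 2-methoxy-3,5,6-trimethyl-4H-pyran-4-one
Conditions: MeOTf, CH2Cl2, 0 °C → rt; aqueous work-up
Reagents that add atoms: methyl trifluoromethanesulfonate COS(=O)(=O)C(F)(F)F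
Why: The hard methylating agent alkylates the lactone carbonyl oxygen and loss of the hydroxyl proton gives the 2-methoxy-4-pyranone, the established regiochemistry for methyl triflate or methyl fluorosulfonate on 4-hydroxy-2-pyranones.

Step 4
Reactants: 5 2-methoxy-3,5,6-trimethyl-4H-pyran-4-one
Product: 7 2-(diazomethyl)-6-methoxy-3,5-dimethyl-4H-pyran-4-one, via trifluoroacetylated pyranone 6 (not isolated)
Conditions: LiHMDS, THF, −78 °C; CF3CO2CH2CF3; dilute HCl work-up; then MsN3, Et3N, H2O, MeCN, rt
Reagents that add atoms: methanesulfonyl azide CS(=O)(=O)N=[N+]=[N-]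
Why: Deacylative (detrifluoroacetylative) diazo transfer: the vinylogous enolate of the 6-methyl group is C-trifluoroacetylated and the activated methylene takes the diazo group from mesyl azide with loss of the trifluoroacetyl group as the N-acyl sulfonamide.

Step 5
Reactants: 8 pent-2-yne; 9 2-bromo-3-methylcyclopent-2-en-1-one
Product: 11 3-methyl-2-[(2E)-pent-2-en-2-yl]cyclopent-2-en-1-one, via alkenylzirconocene chloride 10 (not isolated)
Conditions: Cp2Zr(H)Cl, THF, rt → 40 °C; then 9, Pd(PPh3)4 (5 mol %), ZnCl2 (20 mol %), THF, rt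
Reagents that add atoms: none
Why: Syn hydrozirconation of the internal alkyne, with zirconium at the methyl-bearing carbon under thermodynamic control, fixes the E geometry, and Negishi coupling with the α-bromo enone proceeds with retention (the minor regioisomer is removed by chromatography).

Step 6
Reactants: 7 2-(diazomethyl)-6-methoxy-3,5-dimethyl-4H-pyran-4-one; 11 3-methyl-2-[(2E)-pent-2-en-2-yl]cyclopent-2-en-1-one
Product: 12 racemic 2-{diazo[1-hydroxy-3-methyl-2-((2E)-pent-2-en-2-yl)cyclopent-2-en-1-yl]methyl}-6-methoxy-3,5-dimethyl-4H-pyran-4-one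
Conditions: LDA, THF, −78 °C (7); then 11, −78 °C; AcOH quench at −78 °C
Reagents that add atoms: none
Why: Aldol-type 1,2-addition of the lithiated, vinylogous-acyl-stabilised diazo carbon to the enone carbonyl (as with lithio diazoacetate and ketones) joins the two halves at C5–C6, conjugate addition being blocked by the fully substituted β-carbon, and the carbinol stereocentre is destroyed in step 7.

Step 7
Reactants: 12 racemic diazo carbinol
Product: 13 racemic 2-methoxy-3,5-dimethyl-6-{3-methyl-6-oxo-2-[(2E)-pent-2-en-2-yl]cyclohex-2-en-1-yl}-4H-pyran-4-one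
Conditions: Rh2(OAc)4 (1 mol %), CH2Cl2, 0 °C → rt
Reagents that add atoms: none
Why: Rh2(OAc)4 turns the diazo group into an electrophilic rhodium carbenoid next to the tertiary allylic carbinol, and 1,2-shift of the ring alkenyl carbon C1 from the carbinol carbon C5 to the carbenoid carbon C6, with the hydroxyl oxygen becoming the carbonyl, releases the metal and gives the ring-enlarged ketone. The closest known reaction is the rhodium-catalysed ring expansion of β-hydroxy-α-diazo carbonyl adducts of cyclic ketones (lithio diazoacetate addition then Rh(II) rearrangement, a Tiffeneau–Demjanov-type homologation), here with a vinylogous acyl (pyranonyl) diazo group. The six-membered ring is closed not by a cyclisation but by this carbon-to-carbon 1,2-migration, which inserts C6 between C5 and C1 of the cyclopentene (ring enlargement by one atom). No stereocentre of the target is fixed here, because the new C6–H is enolisable and is methylated enantioselectively in step 8 and the carbinol centre disappears. The step needs alkenyl migration rather than migration of the ring CH2, O–H insertion or cyclopropanation; the sp2 carbon migrates through a bridged, allyl-stabilised transition state (alkenyl over alkyl in carbenoid and diazonium 1,2-shifts), the carbinol carbon carries no hydrogen, and both alkenes are too close to the carbenoid carbon to be cyclopropanated.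

Step 8
Reactants: 13 racemic ring-enlarged ketone
Product: 14 2-methoxy-3,5-dimethyl-6-{(1R)-1,3-dimethyl-6-oxo-2-[(2E)-pent-2-en-2-yl]cyclohex-2-en-1-yl}-4H-pyran-4-one
Conditions: MeI, solid K2CO3, chiral binaphthyl-derived spiro quaternary ammonium bromide (Maruoka type, 2 mol %), toluene, −20 °C
Reagents that add atoms: iodomethane CI
Why: Asymmetric phase-transfer C-methylation of the doubly activated α-CH (ketone plus vinylogous ester), as for α-aryl ketones, goes through an extended enolate that is alkylated at the α-carbon within the chiral ammonium ion pair, so the catalyst alone sets the quaternary stereocentre C6.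

Step 9
Reactants: 14 (R)-configured α-quaternary ketone
Product: 15 2-methoxy-3,5-dimethyl-6-{(1R)-1,3,5-trimethyl-6-oxo-2-[(2E)-pent-2-en-2-yl]cyclohex-2-en-1-yl}-4H-pyran-4-one (both C5 epimers)
Conditions: LDA, THF, −78 °C; MeI, −78 → 0 °C
Reagents that add atoms: iodomethane CI
Why: Kinetic enolisation at the only remaining α-position (C4) and methylation install the C4 methyl group, whose configuration is irrelevant because this carbon becomes sp2 in step 10.

Step 10
Reactants: 15 C4-methylated ketone
Product: 17 2-methoxy-3,5-dimethyl-6-{(1R)-1,3,5-trimethyl-6-oxo-2-[(2E)-pent-2-en-2-yl]cyclohexa-2,4-dien-1-yl}-4H-pyran-4-one, via trimethylsilyl enol ether 16 (not isolated)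
Conditions: LiHMDS, TMSCl, THF, −78 → 0 °C; then Pd(OAc)2 (1.1 equiv), MeCN, rt, exclusion of light
Reagents that add atoms: none
Why: Saegusa–Ito dehydrogenation of the only possible silyl enol ether (C5=C4) proceeds by β-hydride elimination towards the ring C3–H to give the fully conjugated 2,4-dienone, which cannot aromatise because C6 is quaternary.

Step 11
Reactants: 17 dienone
Product: 18 2-{(1S,6R)-6-hydroxy-1,3,5-trimethyl-2-[(2E)-pent-2-en-2-yl]cyclohexa-2,4-dien-1-yl}-6-methoxy-3,5-dimethyl-4H-pyran-4-one (hydroxyl cis to the pyranone)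
Conditions: NaBH4, CeCl3·7H2O, MeOH, −40 °C; base-washed work-up, used at once
Reagents that add atoms: none
Why: Luche 1,2-reduction of the dienone carbonyl (the pyranone carbonyl is inert) delivers hydride to C5 from the face of the C6 methyl group, anti to the bulkier pyranone, so the new C5–H lies on the methyl face.

Step 12
Reactants: 18 dienol
Product: 21 (5S,6R)-6-(6-methoxy-3,5-dimethyl-4-oxo-4H-pyran-2-yl)-2,4,6-trimethyl-5-[(2E)-pent-2-en-2-yl]cyclohexa-1,3-dien-1-yl trifluoromethanesulfonate, via potassium alkoxide 19 (not isolated), via potassium dienolate 20 (not isolated)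
Conditions: KH, 18-crown-6, THF, 0 °C → rt; then PhNTf2, −78 → 0 °C; aq. NH4Cl
Reagents that add atoms: N-phenylbis(trifluoromethanesulfonimide) O=S(=O)(N(c1ccccc1)S(=O)(=O)C(F)(F)F)C(F)(F)F
Why: An alkoxide-accelerated suprafacial [1,5]-sigmatropic hydrogen shift in the cyclohexa-2,4-dien-1-olate (known for cyclic 2,4-dienyl alkoxides) carries the carbinol hydrogen across the ring face from C5 to C1, so C1–H ends on the methyl face and the pentenyl group cis to the pyranone, and the dienolate formed is O-triflated in the same flask.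

Step 13
Reactants: 21 dienyl triflate
Product: 22 2-methoxy-3,5-dimethyl-6-{(1R,6S)-1,3,5-trimethyl-6-[(2E)-pent-2-en-2-yl]cyclohexa-2,4-dien-1-yl}-4H-pyran-4-one
Conditions: Pd(OAc)2 (5 mol %), PPh3 (10 mol %), HCO2H, Et3N, DMF, 60 °C, dark
Reagents that add atoms: none
Why: Palladium-catalysed formate reduction of the enol triflate replaces OTf by H with retention of the diene and without touching the two stereocentres.

Step 14
Reactants: 22 ring diene
Product: 23 2-methoxy-3,5-dimethyl-6-[(1R,4S,7R,8S)-1,5,8-trimethyl-7-((2E)-pent-2-en-2-yl)-2,3-dioxabicyclo[2.2.2]oct-5-en-8-yl]-4H-pyran-4-one (peroxide bridge anti to the pentenyl and pyranonyl groups)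
Conditions: O2, tetraphenylporphyrin (cat.), visible light (>500 nm), CH2Cl2, −78 °C
Reagents that add atoms: dioxygen O=O
Why: Singlet oxygen adds [4+2] to the electron-rich cisoid ring diene (C2 and C5) faster than it undergoes an ene reaction with the isolated side-chain alkene, and from the face opposite to the pentenyl and pyranonyl groups, as in the endoperoxides of related cyclohexadiene pyranones.

Step 15
Reactants: 23 endoperoxide
Product: 25 2-methoxy-3,5-dimethyl-6-{(1R,4R,5R,6S)-2,4,6-trimethyl-5-[(2E)-pent-2-en-2-yl]-7-oxabicyclo[4.1.0]hept-2-en-4-yl}-4H-pyran-4-one, via oxyphosphonium alkoxide betaine 24 (not isolated)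
Conditions: PPh3, CH2Cl2, 0 °C → rt
Reagents that add atoms: none
Why: Triphenylphosphine attacks the less hindered peroxide oxygen (on the secondary carbon C5) and the tertiary alkoxide on C2 closes onto C3 in a syn-SN2′ displacement of triphenylphosphine oxide, giving the C2–C3 oxirane on the face of the former peroxide bridge and the C4=C5 alkene (the known conversion of unsaturated bicyclic endoperoxides into diene monoepoxides).

**Compound list**
1 | methyl 2-methyl-3-oxopentanoate | CCC(=O)C(C)C(=O)OC | starting material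
2 | N-methoxy-N-methylacetamide | CC(=O)N(C)OC | starting material
3 | methyl 2,4-dimethyl-3,5-dioxohexanoate | CC(=O)C(C)C(=O)C(C)C(=O)OC | intermediate
4 | 4-hydroxy-3,5,6-trimethyl-2H-pyran-2-one | Cc1oc(=O)c(C)c(O)c1C | intermediate
5 | 2-methoxy-3,5,6-trimethyl-4H-pyran-4-one | COc1oc(C)c(C)c(=O)c1C | intermediate
6 | 2-methoxy-3,5-dimethyl-6-(3,3,3-trifluoro-2-oxopropyl)-4H-pyran-4-one | COc1oc(CC(=O)C(F)(F)F)c(C)c(=O)c1C | intermediate (not isolated)
7 | 2-(diazomethyl)-6-methoxy-3,5-dimethyl-4H-pyran-4-one | COc1oc(C=[N+]=[N-])c(C)c(=O)c1C | intermediate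
8 | pent-2-yne | CC#CCC | starting material
9 | 2-bromo-3-methylcyclopent-2-en-1-one | CC1=C(Br)C(=O)CC1 | starting material
10 | chloridobis(cyclopentadienyl)[(2E)-pent-2-en-2-yl]zirconium | CC/C=C(\C)[Zr](Cl)(C1C=CC=C1)C1C=CC=C1 | intermediate (not isolated)
11 | 3-methyl-2-[(2E)-pent-2-en-2-yl]cyclopent-2-en-1-one | CC/C=C(\C)C1=C(C)CCC1=O | intermediate
12 | racemic 2-{diazo[1-hydroxy-3-methyl-2-((2E)-pent-2-en-2-yl)cyclopent-2-en-1-yl]methyl}-6-methoxy-3,5-dimethyl-4H-pyran-4-one | CC/C=C(\C)C1=C(C)CCC1(O)C(=[N+]=[N-])c1oc(OC)c(C)c(=O)c1C | intermediate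
13 | racemic 2-methoxy-3,5-dimethyl-6-{3-methyl-6-oxo-2-[(2E)-pent-2-en-2-yl]cyclohex-2-en-1-yl}-4H-pyran-4-one | CC/C=C(\C)C1=C(C)CCC(=O)C1c1oc(OC)c(C)c(=O)c1C | intermediate
14 | 2-methoxy-3,5-dimethyl-6-{(1R)-1,3-dimethyl-6-oxo-2-[(2E)-pent-2-en-2-yl]cyclohex-2-en-1-yl}-4H-pyran-4-one | CC/C=C(\C)C1=C(C)CCC(=O)[C@@]1(C)c1oc(OC)c(C)c(=O)c1C | intermediate
15 | 2-methoxy-3,5-dimethyl-6-{(1R)-1,3,5-trimethyl-6-oxo-2-[(2E)-pent-2-en-2-yl]cyclohex-2-en-1-yl}-4H-pyran-4-one, both C5 epimers | CC/C=C(\C)C1=C(C)CC(C)C(=O)[C@@]1(C)c1oc(OC)c(C)c(=O)c1C | intermediate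
16 | trimethylsilyl enol ether of 15 (C5=C4 enol ether, C6 R) | CC/C=C(\C)C1=C(C)CC(C)=C(O[Si](C)(C)C)[C@@]1(C)c1oc(OC)c(C)c(=O)c1C | intermediate (not isolated)
17 | 2-methoxy-3,5-dimethyl-6-{(1R)-1,3,5-trimethyl-6-oxo-2-[(2E)-pent-2-en-2-yl]cyclohexa-2,4-dien-1-yl}-4H-pyran-4-one | CC/C=C(\C)C1=C(C)C=C(C)C(=O)[C@@]1(C)c1oc(OC)c(C)c(=O)c1C | intermediate
18 | 2-{(1S,6R)-6-hydroxy-1,3,5-trimethyl-2-[(2E)-pent-2-en-2-yl]cyclohexa-2,4-dien-1-yl}-6-methoxy-3,5-dimethyl-4H-pyran-4-one (OH cis to pyranone) | CC/C=C(\C)C1=C(C)C=C(C)[C@@H](O)[C@@]1(C)c1oc(OC)c(C)c(=O)c1C | intermediate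
19 | potassium alkoxide of 18 | CC/C=C(\C)C1=C(C)C=C(C)[C@@H]([O-])[C@@]1(C)c1oc(OC)c(C)c(=O)c1C.[K+] | intermediate (not isolated)
20 | potassium dienolate (C5 enolate; pentenyl at C1 cis to the pyranone at C6) | CC/C=C(\C)[C@H]1C(C)=CC(C)=C([O-])[C@@]1(C)c1oc(OC)c(C)c(=O)c1C.[K+] | intermediate (not isolated)
21 | (5S,6R)-6-(6-methoxy-3,5-dimethyl-4-oxo-4H-pyran-2-yl)-2,4,6-trimethyl-5-[(2E)-pent-2-en-2-yl]cyclohexa-1,3-dien-1-yl trifluoromethanesulfonate | CC/C=C(\C)[C@H]1C(C)=CC(C)=C(OS(=O)(=O)C(F)(F)F)[C@@]1(C)c1oc(OC)c(C)c(=O)c1C | intermediate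
22 | 2-methoxy-3,5-dimethyl-6-{(1R,6S)-1,3,5-trimethyl-6-[(2E)-pent-2-en-2-yl]cyclohexa-2,4-dien-1-yl}-4H-pyran-4-one | CC/C=C(\C)[C@H]1C(C)=CC(C)=C[C@@]1(C)c1oc(OC)c(C)c(=O)c1C | intermediate
23 | 2-methoxy-3,5-dimethyl-6-[(1R,4S,7R,8S)-1,5,8-trimethyl-7-((2E)-pent-2-en-2-yl)-2,3-dioxabicyclo[2.2.2]oct-5-en-8-yl]-4H-pyran-4-one | CC/C=C(\C)[C@H]1[C@@]2(C)C=C(C)[C@H](OO2)[C@@]1(C)c1oc(OC)c(C)c(=O)c1C | intermediate
24 | betaine from 23: triphenylphosphonio-oxy group on C5, alkoxide on C2, both on the former peroxide face | CC/C=C(\C)[C@H]1[C@@]([O-])(C)C=C(C)[C@H](O[P+](c2ccccc2)(c2ccccc2)c2ccccc2)[C@@]1(C)c1oc(OC)c(C)c(=O)c1C | intermediate (not isolated)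
25 | 2-methoxy-3,5-dimethyl-6-{(1R,4R,5R,6S)-2,4,6-trimethyl-5-[(2E)-pent-2-en-2-yl]-7-oxabicyclo[4.1.0]hept-2-en-4-yl}-4H-pyran-4-one | CC/C=C(\C)[C@H]1[C@]2(C)O[C@@H]2C(C)=C[C@@]1(C)c1oc(OC)c(C)c(=O)c1C | target

**Step count and risks**
Total: 15 steps. Longest linear sequence: 14 steps (steps 1–4 and 6–15).

The three steps most likely to fail:

Step 12. After deprotonation the alkoxide may fragment by retro-aldol-type cleavage of the C5–C6 bond (the pyranone stabilises a C6 carbanion) faster than the hydrogen shift occurs, or the dienol may ionise and rearomatise by a 1,2-shift before it is deprotonated. The fallback sets out from 18 and replaces the sigmatropic shift by a metal-hydride delivery. The hydroxyl is acylated (ClCO2Me, pyridine, DMAP, CH2Cl2) to the methyl carbonate F1, which is subjected to Tsuji-type formate hydrogenolysis (Pd2(dba)3, PBu3, HCO2H, Et3N, THF). Palladium ionises anti to the carbonate and so sits on the methyl face of the pentadienyl system, and hydride is delivered from the metal to the more substituted terminus C1 on that same face. This should give the conjugated ring diene directly, returning to the route at 22 and bypassing 21.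

Step 6. The lithiated diazo compound may act as a base towards the hindered, 2,3-disubstituted enone (enolisation), or the adduct may revert (retro-addition), so that little carbinol is obtained. The fallback sets out from 7 and 9 and moves the pentenyl coupling behind the ring enlargement. Lithiated 7 is added to the smaller bromo enone 9 to give the bromo diazo carbinol F2. Rh2(OAc)4 then effects the same 1,2-alkenyl shift to the ring-enlarged bromo ketone F3. Its vinyl bromide is coupled with the alkenylzirconocene 10 (from 8) under the Negishi conditions of step 5, returning to the route at 13.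

Step 15. The phosphine may attack the other peroxide oxygen (the one on C2), which would lead to the regioisomeric C4–C5 oxirane with a C2=C3 alkene. The fallback sets out from 23 and fixes the site of activation. The O–O bond is reduced with thiourea (MeOH, rt) to the cis-ene-1,4-diol F4, which is closed under Mitsunobu conditions (PPh3, DIAD, THF). Only the secondary allylic hydroxyl on C5 can become the oxyphosphonium leaving group, so the tertiary C2 hydroxyl must close onto C3 in the same syn-SN2′ sense, returning to the route at 25.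

**Further compounds**
F1 | step 12 | methyl carbonate of dienol 18 (carbonate on C5, cis to the pyranone) | CC/C=C(\C)C1=C(C)C=C(C)[C@@H](OC(=O)OC)[C@@]1(C)c1oc(OC)c(C)c(=O)c1C
F2 | step 6 | racemic 2-[(2-bromo-1-hydroxy-3-methylcyclopent-2-en-1-yl)(diazo)methyl]-6-methoxy-3,5-dimethyl-4H-pyran-4-one | BrC1=C(C)CCC1(O)C(=[N+]=[N-])c1oc(OC)c(C)c(=O)c1C
F3 | step 6 | racemic 2-(2-bromo-3-methyl-6-oxocyclohex-2-en-1-yl)-6-methoxy-3,5-dimethyl-4H-pyran-4-one | BrC1=C(C)CCC(=O)C1c1oc(OC)c(C)c(=O)c1C
F4 | step 15 | cis-ene-1,4-diol from 23 (hydroxyls on C2 and C5, both anti to the pentenyl and pyranonyl groups) | CC/C=C(\C)[C@H]1[C@@](O)(C)C=C(C)[C@H](O)[C@@]1(C)c1oc(OC)c(C)c(=O)c1C
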